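The numbers in the tables were computed from invented constants, and the scatter is random.

Of the J charged, maple holds 61% as Q, 25% as L and 12% as J at 120 min, so Q and L together carry what J has lost. At 60.0 min, J reads 36% in maple with 1 M of G and 37% in cedar with 2.2 M, so within the scatter G leaves the loss of J unchanged and acts later, on what J gives.

| flask | J | G | D | remark | time |
|---|---|---|---|---|---|
| maple | 0.20 M | 1 M | 0.22 M | run made earlier |  |
| alder | 0.20 M | 1.4 M | 0.22 M | run made earlier |  |
| cedar | 0.20 M | 2.2 M | 0.22 M | run made earlier |  |
| north-west | 0.20 M | 1.00 M | 0.220 M | everything together at the start | 2.0 h |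
| south | 0.20 M | 1.00 M | 0.220 M (fed, over 50 min) | all else is in the flask from the start; the feed brings no volume worth counting | 2.0 h |
| south-east | 0.20 M (fed, over 50 min) | 1.00 M | 0.220 M | all else is in the flask from the start; the feed brings no volume worth counting | 2.0 h |

| run | time / min | Q / % | L / % | J / % |
|---|---|---|---|---|
| maple | 8.00 | 9 | 4 | 87 |
| maple | 25.0 | 25 | 7 | 64 |
| maple | 40.0 | 41 | 10 | 50 |
| maple | 60.0 | 46 | 18 | 36 |
| maple | 90.0 | 56 | 22 | 24 |
| maple | 120 | 61 | 25 | 12 |
| alder | 20.0 | 22 | 8 | 74 |
| alder | 40.0 | 36 | 14 | 50 |
| alder | 60.0 | 46 | 19 | 36 |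
| alder | 80.0 | 54 | 25 | 25 |
| alder | 90.0 | 53 | 27 | 24 |
| alder | 120 | 55 | 29 | 14 |
| cedar | 20.0 | 15 | 12 | 72 |
| cedar | 40.0 | 30 | 17 | 52 |
| cedar | 60.0 | 40 | 26 | 37 |
| cedar | 80.0 | 43 | 29 | 23 |
| cedar | 90.0 | 45 | 32 | 22 |
| cedar | 120 | 54 | 36 | 18 |

(scatter of a reading: 1.5 percentage points)

- a reading or a percentage of L counts all its forms, free or not

- which flask leads in amount of Q, in percent of the J charged ("all alike" within 1.5 percentage points) (north-west / south / south-east / all alike)
- how much Q is there at the end, in percent of the J charged: north-west
- how much Q is there at the end, in percent of the J charged: south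
- how much Q is there at the end, in percent of the J charged: south-east

Two rates then compete for what J gives, taken here as an intermediate: capture by D, proportional to s times D, and capture by G, proportional to G. Here s is the capture factor, the ratio of the two rates at equal amounts of D and G, a selectivity factor. Taking one D per Q and G as constant, the ratio of Q to L integrates in closed form: s equals G times the logarithm of D charged over D remaining, divided by L formed, in molar amounts. The end readings give 16.2 in maple, 16.7 in alder and 20.6 in cedar.

With the reading from maple for s and 1.00 M of G, the two rates match at 0.0618 M of D, below the charge of 0.220 M. North-west repeats maple's recipe, so this reckoning expects about 61% of Q there. The feed in south needs 14.1 min of its 50 min to deliver even that crossing amount, so this reckoning expects L to be favoured at the start of south and Q to end lower there than in north-west. The forecast gives 61%, 48% and 57% for north-west, south and south-east, with north-west leading, and says of south that “much intermediate goes to L”. The flasks end at 63.3%, 51.7% and 57.9%, and north-west leads.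

    J ⇌ Z (K = 0.0966, k = 0.0171 /min)
    D + Z → Q (k = 1000 /M/min)
    G + Z → L (k = 45.0 /M/min)
    D ⇌ X (K = 0.318, k = 0.0171 /min)
    G + L ⇌ E, settled at all times (K = 1.58 /M)

South ends with a ratio of Q to L of 1.46, and that ratio times the G charged over s reads as an effective D of 0.0903 M. The neighbouring flask is south with 1.7 M of G, which moves the crossing amount to 0.105 M. It ends with 42.9% of Q and 44.2% of L, a ratio of 0.972, so its effective D reads 0.102 M. J stands at 12.9% in that neighbouring flask.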